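## The problem

1. Target 10 is a flavanone. Benzo ring A (C4a, C5 to C8, C8a, free OH on C7) is fused to the dihydropyranone ring C (O1, C2, C3, C4=O), and ring B is attached to C2 through the single bond C2–C1'.
2. Ring B carries a methoxy group on C4' flanked by prenyl chains on C3' and C5', so it has a local mirror plane through C1' and C4'.
3. C2 (S) is the only stereocentre. No other centre can direct it, so its configuration must come from a catalyst or reagent.
4. C2 is also the weak point. O1–C2 lies β to the C4 carbonyl, so base (and more slowly acid or heat) opens ring C by retro-oxa-Michael reaction to the achiral 2'-hydroxychalcone. Reclosure gives racemate, and in this 5-deoxy series the open form is not strongly disfavoured.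
5. The trisubstituted prenyl alkenes rule out strong Brønsted or Lewis acids, electrophilic halogen, peracids, hydroboration and catalytic hydrogenation. That removes much of classical flavonoid chemistry and many protecting groups.
6. O7 must end free and O4' methylated. O7–H is a vinylogous carboxylic acid whose anion switches off the C4 carbonyl.
7. The enabling feature is that C2 is both the β-carbon of the C2–C3–C4=O unit of ring C and the only atom linking ring C to ring B. At the chromone oxidation level (C2=C3), a 1,4-addition of a ring B nucleophile therefore makes the C2–C1' bond and the stereocentre together, with O1–C2 already in place and never made or broken.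
8. The matching nucleophilic site C1' is the one ring B carbon that lies para to O4' and between two C–H positions (C2', C6'). Steric control alone puts boron there, and the mirror plane lets both prenyl groups go on in one operation.

## Retrosynthesis

**10 to 9 (O7–Si).** The free phenol is masked as the triisopropylsilyl ether 9.
- Unmasked, O7–H would be deprotonated in the key step, which would turn ring C into an unreactive vinylogous carboxylate and consume the active hydroxo catalyst.
- An acetal would need acid near the prenyl groups, a benzyl ether would need hydrogenolysis, and an ester would not last in aqueous base. A silyl ether leaves with fluoride in a weakly acidic medium.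
- 9 is no simpler in skeleton. The forward step must only cleave O–Si without providing a base that can deprotonate C3.

**9 to 6 + 8 (C2–C1').**
- Of the four bonds at the stereocentre, O1–C2 is the one whose formation is reversible. C2–C3 offers no polar logic that keeps ring C intact. C2–H would require the whole skeleton first, at a higher oxidation level.
- Only the C2–C1' cut divides the molecule into two pieces of similar size, both flat and achiral: boronic acid 6 (all of ring B) and chromone 8 (rings A and C, ready made).
- The forward reaction must transfer the aryl group to the Re face of C2 of 8 under catalyst control, by 1,4- and not 1,2-addition. It must leave the prenyl alkenes alone and run close enough to neutral that 9 does not open.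

**8 to 7 (O7–Si).** 8 comes from commercial 7-hydroxychromone 7 by silylation. Buying rings A and C together removes every ring-forming step from the route. The only demand is clean O-silylation of an acidic phenol.

**6 to 5 (two B–O bonds).** The boronic acid 6 is traced to its pinacol ester 5.
- The ester is the form in which boron can be introduced and carried.
- The free acid is the form that transmetalates to rhodium at low temperature and low base loading, which the labile product needs.
- The forward step must remove pinacol without touching the alkenes or the C–B bond.

**5 to 2 + two of 3, via 4 (C3'–CH2 and C5'–CH2).**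
- Both prenyl groups are cut at the aryl–CH2 bonds at once, which the mirror plane of ring B allows.
- The neighbouring cut at the alkene (metathesis) needs an extra step. The O-to-C route (allyl ether, Claisen rearrangement) can move only one chain per cycle.
- The precursors are dibromide 2 and prenyl bromide 3, used as its zinc reagent 4.
- The forward reaction must couple twice with linear selectivity and leave the boronate alone. A base-free Negishi coupling can do this.

**2 to 1 (C1'–B).**
- The boron is removed to give commercial 2,6-dibromoanisole 1.
- A halogen–metal route would need a third halogen distinguishable from the other two. C–H borylation needs none, because only one C–H of 1 is unhindered.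
- Placing this step first keeps the iridium catalyst away from any alkene.

## Roads not taken

**Alternative 1:** cut O1–C2, the most obvious plan.
- Forward route: Claisen–Schmidt condensation of aldehyde A1 with acetophenone A2 gives chalcone A3. A chiral base, thiourea or acid catalyst then closes ring C by asymmetric 6-endo oxa-Michael addition.
- The ring closure is the exact reverse of the racemisation, so any catalyst that closes ring C can also open it, and enantiomeric purity is at best kinetic.
- A plain chalcone such as A3 is a weak acceptor that does not cyclise fully in the 5-deoxy series. A removable ester on C3 is therefore usually needed, which adds its installation and an acidic decarboxylation next to two prenyl groups.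
- The strongly basic condensation forces a base-stable, acid-labile group on O7.
- The chosen plan never touches O1–C2, needs no activating group and builds no ring.

**Alternative 2:** cut C4–C4a, with O1–C2 made earlier by substitution.
- Forward route: (R)-hydroxy ester A4 is etherified with a ring A phenol under Mitsunobu inversion and saponified to the (S)-aryloxy acid A5. Intramolecular Friedel–Crafts acylation then closes ring C.
- The stereocentre is set outside the labile β-aryloxy ketone, which is attractive.
- However, A4 is an electron-rich benzylic alcohol that can ionise or eliminate during the Mitsunobu step.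
- The acylation needs strong acid or anhydride activation that protonates prenyl alkenes and can expel the phenol from A5.
- Ring closure can occur at two positions of ring A.
- The sequence is several steps longer than the chosen one.

**Alternative 3:** cut C2–H.
- Forward route: flavone A6 undergoes asymmetric conjugate reduction under copper hydride catalysis (Cu(OAc)2, a chiral bisphosphine and a silane).
- A6 already contains every atom of the target, so it must first be assembled. The options are acylation, Baker–Venkataraman shift and acidic cyclodehydration, or oxidative arylation of 8 with 6. The extra unsaturation must then be taken back.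
- C2 of A6 is a β,β-disubstituted acceptor stabilised by both O1 and ring B, and is much less electrophilic than C2–H of 8.
- The catalyst must tell a flat aryl group from O1. The copper enolate can expel the phenoxide, and C4 can be over-reduced.
- The chosen plan reaches the same oxidation level directly and one step earlier.

Key step: step 5

Assumption: 1, 3, 7 and both enantiomers of the diene ligand are taken as commercial. The sense of induction in step 5 is assigned by analogy with six-membered cyclic enones and would be corrected by using the other ligand enantiomer.

## Steps

Step 1
Reactants: 1 1,3-dibromo-2-methoxybenzene (2,6-dibromoanisole)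
Product: 2 2-(3,5-dibromo-4-methoxyphenyl)-4,4,5,5-tetramethyl-1,3,2-dioxaborolane
Conditions: B2pin2 (1.0 equiv), [Ir(OMe)(cod)]2 (1 mol %), 4,4'-di-tert-butyl-2,2'-bipyridine (2 mol %), THF, 60 °C
Reagents that add atoms: bis(pinacolato)diboron, CC1(C)OB(OC1(C)C)B1OC(C)(C)C(C)(C)O1
Why: Iridium-catalysed aromatic C–H borylation is governed by sterics: in 1 the positions C4 and C6 are ortho to bromine and only C5–H (para to OMe) lies between two hydrogens, so a single boronate is expected. Aryl bromides and the methyl ether are inert to this catalyst, and running the step before prenylation keeps catalyst and borane away from any alkene.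

Step 2
Reactants: 2 2-(3,5-dibromo-4-methoxyphenyl)-4,4,5,5-tetramethyl-1,3,2-dioxaborolane; 3 1-bromo-3-methylbut-2-ene (prenyl bromide)
Product: 5 2-[4-methoxy-3,5-bis(3-methylbut-2-en-1-yl)phenyl]-4,4,5,5-tetramethyl-1,3,2-dioxaborolane, via prenylzinc bromide 4 (not isolated)
Conditions: 3 (2.6 equiv), Zn dust, LiCl, THF, 0 °C; then 2, Pd(OAc)2 (2 mol %), SPhos (2-dicyclohexylphosphino-2',6'-dimethoxybiphenyl, 4 mol %), THF, rt
Reagents that add atoms: none
Why: Twofold Negishi coupling: LiCl-assisted zinc insertion turns 3 into 4, and a bulky dialkylbiarylphosphine on zerovalent palladium favours fast reductive elimination at the less hindered primary allyl terminus, which should give the linear prenyl arene at both equivalent C–Br sites. The medium contains no base, so the pinacol boronate cannot transmetalate to palladium and is carried through unchanged.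

Step 3
Reactants: 5 2-[4-methoxy-3,5-bis(3-methylbut-2-en-1-yl)phenyl]-4,4,5,5-tetramethyl-1,3,2-dioxaborolane
Product: 6 [4-methoxy-3,5-bis(3-methylbut-2-en-1-yl)phenyl]boronic acid
Conditions: NaIO4 (3 equiv), NH4OAc (3 equiv), acetone/H2O, rt
Reagents that add atoms: water, O
Why: Hydrolysis of a pinacol boronate is an equilibrium that periodate pulls over by glycol cleavage of the released pinacol. NaIO4 alone does not attack isolated alkenes, and the NH4OAc buffer keeps the medium near neutral.

Step 4
Reactants: 7 7-hydroxy-4H-chromen-4-one (7-hydroxychromone)
Product: 8 7-[(triisopropylsilyl)oxy]-4H-chromen-4-one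
Conditions: i-Pr3SiCl (1.2 equiv), imidazole (2.5 equiv), DMF, rt
Reagents that add atoms: triisopropylsilyl chloride, CC(C)[Si](Cl)(C(C)C)C(C)C
Why: Standard silylation of an acidic phenol. The bulky silyl ether should withstand the mildly basic two-phase medium of step 5 better than smaller silyl groups, yet it leaves with fluoride without acid, base or hydrogen.

Step 5
Reactants: 6 [4-methoxy-3,5-bis(3-methylbut-2-en-1-yl)phenyl]boronic acid; 8 7-[(triisopropylsilyl)oxy]-4H-chromen-4-one
Product: 9 (2S)-2-[4-methoxy-3,5-bis(3-methylbut-2-en-1-yl)phenyl]-7-[(triisopropylsilyl)oxy]-2,3-dihydro-4H-chromen-4-one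
Conditions: 6 (1.5 equiv), [RhCl(C2H4)2]2 (2.5 mol %), (1S,4S)-2,5-diphenylbicyclo[2.2.2]octa-2,5-diene ((S,S)-Ph-bod*, 5.5 mol %), KOH (10 mol %), toluene/H2O, 30–40 °C
Reagents that add atoms: none
Why: This is a Hayashi–Miyaura asymmetric 1,4-addition, a reaction type known for arylboronic acids and chromones under chiral diene or bisphosphine complexes of monovalent rhodium. KOH converts the chloride dimer into the hydroxo complex, which transmetalates with 6; the aryl–rhodium species binds C2=C3 of 8, migratory insertion puts the aryl group on C2 and rhodium on C3 (oxa-π-allyl with C4=O), and water protonates C3 and returns the hydroxo complex. No ring is closed: ring C comes complete with 8, so there is no mode of closure to control and O1–C2 is neither made nor broken. The new stereocentre C2 is controlled by the ligand alone: one phenyl group of the C2-symmetric diene blocks the quadrant that the C4 carbonyl and ring A would occupy in the disfavoured orientation, so 8 should offer the Re face of C2 (O1 > C3 > H) to the aryl group, which gives S, just as (S,S)-dienes of this type give the S product with cyclohex-2-enone. The step needs 1,4- over 1,2-selectivity, secured by the soft aryl–rhodium species and, for the product ketone, by mild temperature and a small excess of 6. It needs chemoselectivity for C2=C3 over the two prenyl alkenes, secured because these are trisubstituted, unpolarised and unable to displace the chelating diene. It needs fast aryl transfer, helped by the absence of ortho substituents next to boron in 6 (C2' and C6' bear hydrogen). It needs retention of configuration in 9, secured by the almost neutral medium buffered by the boronic acid and by the silyl ether, which prevents a 7-phenoxide.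

Step 6
Reactants: 9 (2S)-2-[4-methoxy-3,5-bis(3-methylbut-2-en-1-yl)phenyl]-7-[(triisopropylsilyl)oxy]-2,3-dihydro-4H-chromen-4-one
Product: 10 (2S)-7-hydroxy-2-[4-methoxy-3,5-bis(3-methylbut-2-en-1-yl)phenyl]-2,3-dihydro-4H-chromen-4-one
Conditions: KHF2 (2 equiv), MeOH, rt
Reagents that add atoms: none
Why: This is a fluoride-mediated cleavage of an aryl silyl ether; the 7-aryloxide, para to C4=O, is a very good leaving group from silicon, so the weakly acidic bifluoride should suffice. No base able to deprotonate C3 is present, so C2 should keep its configuration, and the prenyl groups and the methyl ether are inert.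

## Compound list

1 | 1,3-dibromo-2-methoxybenzene (2,6-dibromoanisole) | COc1c(Br)cccc1Br | starting material
2 | 2-(3,5-dibromo-4-methoxyphenyl)-4,4,5,5-tetramethyl-1,3,2-dioxaborolane | COc1c(Br)cc(B2OC(C)(C)C(C)(C)O2)cc1Br | intermediate
3 | 1-bromo-3-methylbut-2-ene (prenyl bromide) | CC(C)=CCBr | starting material
4 | (3-methylbut-2-en-1-yl)zinc bromide (prenylzinc bromide) | CC(C)=CC[Zn]Br | intermediate
5 | 2-[4-methoxy-3,5-bis(3-methylbut-2-en-1-yl)phenyl]-4,4,5,5-tetramethyl-1,3,2-dioxaborolane | COc1c(CC=C(C)C)cc(B2OC(C)(C)C(C)(C)O2)cc1CC=C(C)C | intermediate
6 | [4-methoxy-3,5-bis(3-methylbut-2-en-1-yl)phenyl]boronic acid | COc1c(CC=C(C)C)cc(B(O)O)cc1CC=C(C)C | intermediate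
7 | 7-hydroxy-4H-chromen-4-one | O=c1ccoc2cc(O)ccc12 | starting material
8 | 7-[(triisopropylsilyl)oxy]-4H-chromen-4-one | O=c1ccoc2cc(O[Si](C(C)C)(C(C)C)C(C)C)ccc12 | intermediate
9 | (2S)-2-[4-methoxy-3,5-bis(3-methylbut-2-en-1-yl)phenyl]-7-[(triisopropylsilyl)oxy]-2,3-dihydro-4H-chromen-4-one | COc1c(CC=C(C)C)cc([C@@H]2CC(=O)c3ccc(O[Si](C(C)C)(C(C)C)C(C)C)cc3O2)cc1CC=C(C)C | intermediate
10 | (2S)-7-hydroxy-2-[4-methoxy-3,5-bis(3-methylbut-2-en-1-yl)phenyl]-2,3-dihydro-4H-chromen-4-one | COc1c(CC=C(C)C)cc([C@@H]2CC(=O)c3ccc(O)cc3O2)cc1CC=C(C)C | target

## Count and risks

Total steps: 6. Longest linear sequence: 5 steps (1, 2, 5, 6, 9, 10). Step 4 is the one-step side branch.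

**Step 5 (key step).**
- What may go wrong: O1 and the 7-silyloxy group both push electron density into the enone. Insertion may therefore be slow, and protodeboronation of the electron-rich 6 may outrun it.
- Compensating with longer times, more base or more heat would let ring C of the product open and close reversibly, which would erode the enantiomeric purity. Facial selectivity may also be lower than with simple cyclic enones.
- Fallback: it sets out from 6 and 8 and comes back at 9.
  - The C2–C1' bond is first made without stereocontrol under forcing conditions ([Rh(OH)(cod)]2, dioxane/H2O, 60–80 °C, larger excess of 6). This gives the racemic flavanone silyl ether F1.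
  - The lability of C2 is then put to use in an asymmetric transfer hydrogenation run as a dynamic kinetic resolution (RuCl[(S,S)-TsDPEN](p-cymene), HCO2H/DBU, MeCN). The amine base racemises F1 through ring opening, while the catalyst reduces the S enantiomer faster. Both enantiomers should funnel into the cis-(2S,4S)-flavan-4-ol F2, in which C2 can no longer epimerise.
  - Oxidation with Dess–Martin periodinane and NaHCO3 in CH2Cl2 at 0 °C restores the ketone and gives 9.

**Step 2.**
- What may go wrong: allylic transposition during transmetalation or reductive elimination would place a 1,1-dimethylallyl group on one of the two sites. Because two couplings are needed, any regiochemical leakage counts twice.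
- The reaction may also stall after the first coupling, and 4 may homocouple.
- Fallback: it sets out from 2 and comes back at 5.
  - Twofold Negishi coupling of 2 with allylzinc bromide under the same palladium catalyst has no regiochemical question, because the allyl group is symmetrical. It gives the diallyl boronate F3.
  - Two-directional cross-metathesis of F3 with 2-methylbut-2-ene as co-solvent then builds both trisubstituted alkenes and gives 5. The catalyst is the second-generation Grubbs catalyst, RuCl2(=CHPh)(PCy3)(H2IMes), in CH2Cl2 at 40 °C.

**Step 6.**
- What may go wrong: partial racemisation during or after silyl cleavage. This would happen if fluoride or the liberated phenoxide acts as a base on C3–H and starts the retro-oxa-Michael opening, in the flask or on silica.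
- Fallback: it sets out from 6 and 7 and comes back at 10, and it avoids the protecting group altogether.
  - The free phenol 7 is arylated with 6 under a base-free cationic catalyst of divalent palladium (Pd(OCOCF3)2, (R)-t-BuPyOx, NH4PF6, H2O, ClCH2CH2Cl, 40–60 °C). The ligand enantiomer is again assigned by analogy with six-membered cyclic enones.
  - Without base, O7–H stays protonated and 10 forms directly. Steps 4 and 6 fall away and no new compound is made.
  - The cost is exposure of the prenyl alkenes to an electrophilic palladium species, which is why this is not the first choice.

## Further compounds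

F1 | step 5 | rac-2-[4-methoxy-3,5-bis(3-methylbut-2-en-1-yl)phenyl]-7-[(triisopropylsilyl)oxy]-2,3-dihydro-4H-chromen-4-one | COc1c(CC=C(C)C)cc(C2CC(=O)c3ccc(O[Si](C(C)C)(C(C)C)C(C)C)cc3O2)cc1CC=C(C)C
F2 | step 5 | (2S,4S)-2-[4-methoxy-3,5-bis(3-methylbut-2-en-1-yl)phenyl]-7-[(triisopropylsilyl)oxy]-3,4-dihydro-2H-chromen-4-ol | COc1c(CC=C(C)C)cc([C@@H]2C[C@H](O)c3ccc(O[Si](C(C)C)(C(C)C)C(C)C)cc3O2)cc1CC=C(C)C
F3 | step 2 | 2-[4-methoxy-3,5-di(prop-2-en-1-yl)phenyl]-4,4,5,5-tetramethyl-1,3,2-dioxaborolane | COc1c(CC=C)cc(B2OC(C)(C)C(C)(C)O2)cc1CC=C
F0 | step 6 | none | none
A1 | alternative 1 | 4-methoxy-3,5-bis(3-methylbut-2-en-1-yl)benzaldehyde | COc1c(CC=C(C)C)cc(C=O)cc1CC=C(C)C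
A2 | alternative 1 | 1-[2-hydroxy-4-(methoxymethoxy)phenyl]ethan-1-one | CC(=O)c1ccc(OCOC)cc1O
A3 | alternative 1 | (E)-1-[2-hydroxy-4-(methoxymethoxy)phenyl]-3-[4-methoxy-3,5-bis(3-methylbut-2-en-1-yl)phenyl]prop-2-en-1-one | COCOc1ccc(C(=O)/C=C/c2cc(CC=C(C)C)c(OC)c(CC=C(C)C)c2)c(O)c1
A4 | alternative 2 | methyl (3R)-3-hydroxy-3-[4-methoxy-3,5-bis(3-methylbut-2-en-1-yl)phenyl]propanoate | COC(=O)C[C@@H](O)c1cc(CC=C(C)C)c(OC)c(CC=C(C)C)c1
A5 | alternative 2 | (3S)-3-(3-hydroxyphenoxy)-3-[4-methoxy-3,5-bis(3-methylbut-2-en-1-yl)phenyl]propanoic acid | OC(=O)C[C@H](Oc1cccc(O)c1)c1cc(CC=C(C)C)c(OC)c(CC=C(C)C)c1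
A6 | alternative 3 | 2-[4-methoxy-3,5-bis(3-methylbut-2-en-1-yl)phenyl]-7-[(triisopropylsilyl)oxy]-4H-chromen-4-one | COc1c(CC=C(C)C)cc(-c2cc(=O)c3ccc(O[Si](C(C)C)(C(C)C)C(C)C)cc3o2)cc1CC=C(C)C
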